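The C3–O bond is traced back to a C3–H bond. The feature exploited lies in ring B (the dihydrofuran ring): once the formyl carbon on C1' is carried as a carboxylic acid, the benzylic C3–H sits gamma to that carboxyl carbon, so a carboxyl oxygen radical can reach only the C3 hydrogen on the face of the C2 side chain. One oxidative operation therefore forms the C3–O bond, closes a cis-fused γ-lactone and sets C3 relative to C2. The precursor is (R)-2-(5-acetyl-2,3-dihydrobenzofuran-2-yl)acrylic acid 14, assembled by catalytic asymmetric closure of a phenol onto a Morita–Baylis–Hillman carbonate; the lactone is afterwards reduced and unpacked into the C3 acetate and the enal.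

Key step: step 10

Numbering used: O1, C2, C3, C3a, C4 to C7, C7a for the dihydrobenzofuran (ring A benzene, ring B dihydrofuran); C1' is the vinyl carbon on C2.
In step 8 the catalyst, quinidine-derived (DHQD)2PHAL or quinine-derived (DHQ)2PHAL, is defined as the pseudoenantiomer that analysis shows to give the (2R) ether.

Step 1
Reactants: 1 4-hydroxyacetophenone; 2 allyl bromide
Product: 3 4-(allyloxy)acetophenone
Conditions: K2CO3, acetone, reflux
Reagents that add atoms: none
Why: Williamson ether synthesis: the acidic phenol is deprotonated by K2CO3 and alkylated at oxygen by the primary allylic bromide, the ketone being inert.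

Step 2
Reactants: 3 4-(allyloxy)acetophenone
Product: 5 3-allyl-4-hydroxyacetophenone, via ortho-dienone 4 (not isolated)
Conditions: N,N-diethylaniline, 200 °C
Reagents that add atoms: none
Why: Aromatic Claisen rearrangement: the [3,3] shift delivers the allyl group to the ortho carbon (para is blocked by the acetyl group) and dienone 4 tautomerises to the phenol.

Step 3
Reactants: 5 3-allyl-4-hydroxyacetophenone
Product: 6 3-allyl-4-(triisopropylsilyloxy)acetophenone
Conditions: iPr3SiCl, imidazole, DMF, 25 °C
Reagents that add atoms: chlorotriisopropylsilane, CC(C)[Si](Cl)(C(C)C)C(C)C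
Why: Silyl ether protection of the phenol for the ozonolysis, the amine-mediated step 5 and the carbonate formation; the bulky triisopropylsilyl group is chosen because an aryl silyl ether para to an acyl group is otherwise easily lost or transferred to a neighbouring alkoxide.

Step 4
Reactants: 6 3-allyl-4-(triisopropylsilyloxy)acetophenone
Product: 8 2-[5-acetyl-2-(triisopropylsilyloxy)phenyl]acetaldehyde, via secondary ozonide 7 (not isolated)
Conditions: O3, CH2Cl2, −78 °C; then PPh3, −78 to 25 °C
Reagents that add atoms: ozone, [O-][O+]=O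
Why: Ozonolysis (Criegee mechanism) with reductive work-up: ozone should add to the terminal alkene far faster than to the acyl-deactivated arene, and the aldehyde is taken on crude because arylacetaldehydes enolise readily.

Step 5
Reactants: 8 2-[5-acetyl-2-(triisopropylsilyloxy)phenyl]acetaldehyde; 9 methyl acrylate
Product: 10 methyl 4-[5-acetyl-2-(triisopropylsilyloxy)phenyl]-3-hydroxy-2-methylenebutanoate (racemic)
Conditions: DABCO (1 equiv), methyl acrylate (neat, excess), 25 °C
Reagents that add atoms: none
Why: Morita–Baylis–Hillman reaction: the DABCO–acrylate ammonium enolate adds to the aldehyde (the aryl ketone is not electrophilic enough) and loss of DABCO gives the allylic alcohol, whose stereocentre need not be controlled because step 8 erases it.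

Step 6
Reactants: 10 methyl 4-[5-acetyl-2-(triisopropylsilyloxy)phenyl]-3-hydroxy-2-methylenebutanoate
Product: 11 methyl 4-[5-acetyl-2-(triisopropylsilyloxy)phenyl]-3-(tert-butoxycarbonyloxy)-2-methylenebutanoate (racemic)
Conditions: Boc2O, DMAP (10 mol %), CH2Cl2, 0 to 25 °C
Reagents that add atoms: di-tert-butyl dicarbonate, CC(C)(C)OC(=O)OC(=O)OC(C)(C)C
Why: DMAP-catalysed carbonate formation at the only free hydroxyl turns it into a leaving group that releases its own base (tert-butoxide after loss of CO2) in step 8.

Step 7
Reactants: 11 the silyl-protected carbonate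
Product: 12 methyl 4-(5-acetyl-2-hydroxyphenyl)-3-(tert-butoxycarbonyloxy)-2-methylenebutanoate (racemic)
Conditions: Bu4NF, AcOH (1:1), THF, 0 °C
Reagents that add atoms: none
Why: Fluoride desilylation of the aryl silyl ether, buffered with AcOH so that the phenol stays protonated and cannot attack the allylic carbonate before the chiral catalyst is present.

Step 8
Reactants: 12 methyl 4-(5-acetyl-2-hydroxyphenyl)-3-(tert-butoxycarbonyloxy)-2-methylenebutanoate
Product: 13 methyl 2-[(2R)-5-acetyl-2,3-dihydrobenzofuran-2-yl]prop-2-enoate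
Conditions: (DHQD)2PHAL or (DHQ)2PHAL (10 mol %; whichever gives the (2R) ether), toluene (0.05 M), 0 to 25 °C
Reagents that add atoms: none
Why: Lewis-base-catalysed allylic substitution of a Morita–Baylis–Hillman carbonate (SN2' addition of the quinuclidine nitrogen, then SN2' return of the nucleophile): the liberated tert-butoxide deprotonates the phenol and the phenoxide closes ring B 5-exo-trig on the chiral allylammonium ion, so C2 is set by the catalyst and both enantiomers of 12 converge on one product.

Step 9
Reactants: 13 methyl 2-[(2R)-5-acetyl-2,3-dihydrobenzofuran-2-yl]prop-2-enoate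
Product: 14 2-[(2R)-5-acetyl-2,3-dihydrobenzofuran-2-yl]prop-2-enoic acid
Conditions: LiOH, THF/H2O, 0 °C; then aqueous HCl to pH 3
Reagents that add atoms: lithium hydroxide, [Li+].[OH-]
Why: Ester saponification (acyl–oxygen cleavage): C2–H is not alpha to the carbonyl group so the stereocentre cannot be lost by enolisation, the low temperature limits conjugate addition of hydroxide to the acrylate, and the acid offers a crystallisation point for raising enantiopurity.

Step 10
Reactants: 14 2-[(2R)-5-acetyl-2,3-dihydrobenzofuran-2-yl]prop-2-enoic acid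
Product: 17 cis-fused tricyclic α-methylene-γ-butyrolactone bearing the C5 acetyl group (C2 S and C3 S), via acyl hypoiodite 15 (not isolated), via C3 iodide 16 (not isolated)
Conditions: PhI(OAc)2 (1.5 equiv), I2 (0.5 equiv), 1,2-dichloroethane, visible light (white LED), 25 °C, argon
Reagents that add atoms: none
Why: Proposed new method: ligand exchange with acetyl hypoiodite gives acyl hypoiodite 15, whose O–I bond is cleaved by light to a carboxyl radical that, being vinylogous to an aroyloxy radical, loses CO2 only slowly and instead takes the C3 hydrogen on its own face through a six-membered (1,5) transition state. The benzylic C3 radical is capped by iodine to give 16, which ionises with help from the ring oxygen O1 (an ortho-alkoxybenzyl cation) and is captured by the carboxyl oxygen. The closest known reaction type is the hypervalent-iodine/halogen lactonisation of 2-alkylbenzoic acids to phthalides, of which this is the non-aromatic acrylic-acid counterpart with C1'=CH2 standing in for the arene bond. The one new ring is the γ-lactone, closed in the 5-exo-tet mode at C3. The new C3 centre is controlled by the existing C2 centre, because the three-atom tether can span the C2–C3 bond only on the face of the side chain and so only the cis-fused (3S) lactone can form. The step needs C3–H over the weaker C2–H, lactone closure over loss of HI to a benzofuran, and an intact arene: the 1,5-geometry (C2–H would demand a five-membered transition state) secures the first, base-free conditions at 25 °C with fast intramolecular capture are relied on for the second, and the C5 acetyl group, kept unreduced for this purpose, deactivates ring A toward iodination.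

Step 11
Reactants: 17 the lactone ketone
Product: 18 the same lactone with the C5 acetyl group reduced to a (1R)-1-hydroxyethyl group
Conditions: (S)-2-methyl-CBS-oxazaborolidine (15 mol %), BH3·SMe2 (0.7 equiv), THF, −20 °C; then MeOH
Reagents that add atoms: none
Why: Corey–Bakshi–Shibata reduction: the (S)-oxazaborolidine should deliver hydride to the Si face of the aryl methyl ketone as it does for acetophenone, setting the (R) carbinol under catalyst control, while the lactone and its electron-poor alkene are left alone by borane at this temperature.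

Step 12
Reactants: 18 the (1R)-hydroxyethyl lactone
Product: 19 the (1R)-1-(triethylsilyloxy)ethyl lactone
Conditions: Et3SiCl, imidazole, CH2Cl2, 0 °C
Reagents that add atoms: chlorotriethylsilane, CC[Si](Cl)(CC)CC
Why: Silyl ether formation at the only hydroxyl, with a triethylsilyl group chosen so that it can later be removed beside a tert-butyldiphenylsilyl ether.

Step 13
Reactants: 19 the silyl-protected lactone
Product: 21 (2S,3S)-2-(3-hydroxyprop-1-en-2-yl)-5-[(1R)-1-(triethylsilyloxy)ethyl]-2,3-dihydrobenzofuran-3-ol, via lactol 20 (not isolated)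
Conditions: iBu2AlH (4 equiv), CH2Cl2, −78 to 0 °C; then aqueous potassium sodium tartrate (KNaC4H4O6)
Reagents that add atoms: none
Why: iBu2AlH reduction of the temporary lactone through the lactol (as its aluminium alkoxide) to the diol: the reagent adds 1,2 and not in conjugate fashion to the α-methylene unit, and no stereocentre is touched.

Step 14
Reactants: 21 the diol
Product: 22 (2S,3S)-2-[3-(tert-butyldiphenylsilyloxy)prop-1-en-2-yl]-5-[(1R)-1-(triethylsilyloxy)ethyl]-2,3-dihydrobenzofuran-3-ol
Conditions: tBuPh2SiCl (1.1 equiv), imidazole, CH2Cl2, 0 °C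
Reagents that add atoms: tert-butylchlorodiphenylsilane, CC(C)(C)[Si](Cl)(c1ccccc1)c1ccccc1
Why: Selective silylation: the bulky silyl chloride should take the primary allylic hydroxyl and leave the hindered secondary benzylic C3 hydroxyl free.

Step 15
Reactants: 22 the mono-silylated C3 alcohol
Product: 23 the C3 acetate of 22 (2S,3S; both silyl ethers retained)
Conditions: Ac2O, pyridine, DMAP (catalytic), CH2Cl2, 0 to 25 °C
Reagents that add atoms: acetic anhydride, CC(=O)OC(C)=O
Why: DMAP-catalysed O-acetylation of the remaining hydroxyl, which does not touch the C3–O bond and so retains the configuration set in step 10.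

Step 16
Reactants: 23 the C3 acetate bis-silyl ether
Product: 24 the C3 acetate with a free (1R)-1-hydroxyethyl group at C5 and the primary tert-butyldiphenylsilyl ether retained
Conditions: HF·pyridine, pyridine, THF, 0 °C
Reagents that add atoms: none
Why: Selective fluoride desilylation: a secondary triethylsilyl ether is cleaved far faster than a primary tert-butyldiphenylsilyl ether, and the buffered fluoride conditions are preferred to acidic methanolysis because the carbinol carbon is a para-alkoxybenzylic centre that could ionise and racemise under acid.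

Step 17
Reactants: 24 the side-chain alcohol; 25 angelic acid
Product: 27 the (1R)-angelate of 24 (C3 acetate and primary silyl ether retained), via mixed anhydride 26 (not isolated)
Conditions: 25, 2,4,6-Cl3C6H2COCl, Et3N, toluene, 25 °C; then 24, toluene, 75 °C
Reagents that add atoms: none
Why: Yamaguchi esterification: the hindered trichlorobenzoyl carbonyl of the mixed anhydride steers the alcohol to the angeloyl carbonyl, the omission of a nucleophilic catalyst is meant to prevent Z to E isomerisation to the tiglate, and acylation at oxygen retains the (R) centre.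

Step 18
Reactants: 27 the silyl-protected angelate
Product: 28 (2S,3S)-3-acetoxy-2-(3-hydroxyprop-1-en-2-yl)-5-[(1R)-1-(angeloyloxy)ethyl]-2,3-dihydrobenzofuran
Conditions: Bu4NF, AcOH (1:1), THF, 0 to 25 °C
Reagents that add atoms: none
Why: Fluoride desilylation buffered with AcOH, so that neither an alkoxide nor basic fluoride is present to migrate, cleave or eliminate the C3 acetate or to touch the angelate.

Step 19
Reactants: 28 the allylic alcohol
Product: 29 the target, (2S,3S)-3-acetoxy-2-(3-oxoprop-1-en-2-yl)-5-[(1R)-1-(angeloyloxy)ethyl]-2,3-dihydrobenzofuran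
Conditions: MnO2 (activated, excess), CH2Cl2, 25 °C
Reagents that add atoms: none
Why: MnO2 oxidation of the primary allylic alcohol to the enal under neutral conditions, placed last because the enal makes C2–H acidic and base could then eliminate the C3 acetate to a benzofuran.

Compound list
1 | 4-hydroxyacetophenone | CC(=O)c1ccc(O)cc1 | starting material
2 | allyl bromide | C=CCBr | starting material
3 | 4-(allyloxy)acetophenone | CC(=O)c1ccc(OCC=C)cc1 | intermediate
4 | 4-acetyl-6-allylcyclohexa-2,4-dien-1-one (ortho-dienone, racemic, not isolated) | O=C1C=CC(C(C)=O)=CC1CC=C | intermediate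
5 | 3-allyl-4-hydroxyacetophenone | CC(=O)c1ccc(O)c(CC=C)c1 | intermediate
6 | 3-allyl-4-(triisopropylsilyloxy)acetophenone | CC(=O)c1ccc(O[Si](C(C)C)(C(C)C)C(C)C)c(CC=C)c1 | intermediate
7 | 3-[5-acetyl-2-(triisopropylsilyloxy)benzyl]-1,2,4-trioxolane (secondary ozonide, not isolated) | CC(=O)c1ccc(O[Si](C(C)C)(C(C)C)C(C)C)c(CC2OCOO2)c1 | intermediate
8 | 2-[5-acetyl-2-(triisopropylsilyloxy)phenyl]acetaldehyde | CC(=O)c1ccc(O[Si](C(C)C)(C(C)C)C(C)C)c(CC=O)c1 | intermediate
9 | methyl acrylate | C=CC(=O)OC | starting material
10 | methyl 4-[5-acetyl-2-(triisopropylsilyloxy)phenyl]-3-hydroxy-2-methylenebutanoate (racemic) | C=C(C(=O)OC)C(O)Cc1cc(C(C)=O)ccc1O[Si](C(C)C)(C(C)C)C(C)C | intermediate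
11 | methyl 4-[5-acetyl-2-(triisopropylsilyloxy)phenyl]-3-(tert-butoxycarbonyloxy)-2-methylenebutanoate (racemic) | C=C(C(=O)OC)C(OC(=O)OC(C)(C)C)Cc1cc(C(C)=O)ccc1O[Si](C(C)C)(C(C)C)C(C)C | intermediate
12 | methyl 4-(5-acetyl-2-hydroxyphenyl)-3-(tert-butoxycarbonyloxy)-2-methylenebutanoate (racemic) | C=C(C(=O)OC)C(OC(=O)OC(C)(C)C)Cc1cc(C(C)=O)ccc1O | intermediate
13 | methyl 2-[(2R)-5-acetyl-2,3-dihydrobenzofuran-2-yl]prop-2-enoate | C=C(C(=O)OC)[C@@H]1Oc2ccc(C(C)=O)cc2C1 | intermediate
14 | 2-[(2R)-5-acetyl-2,3-dihydrobenzofuran-2-yl]prop-2-enoic acid | C=C(C(=O)O)[C@@H]1Oc2ccc(C(C)=O)cc2C1 | intermediate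
15 | acyl hypoiodite of acid 14 (not isolated) | C=C(C(=O)OI)[C@@H]1Oc2ccc(C(C)=O)cc2C1 | intermediate
16 | 2-[(2S)-5-acetyl-3-iodo-2,3-dihydrobenzofuran-2-yl]prop-2-enoic acid (either C3 epimer, not isolated) | C=C(C(=O)O)[C@@H]1Oc2ccc(C(C)=O)cc2C1I | intermediate
17 | 5-acetyl-2,3-dihydrobenzofuran whose C3 oxygen and C1' carboxyl carbon form a cis-fused α-methylene-γ-butyrolactone (2S,3S) | C=C(C3=O)[C@@H]1Oc2ccc(C(C)=O)cc2[C@@H]1O3 | intermediate
18 | lactone 17 with a (1R)-1-hydroxyethyl group at C5 (2S,3S) | C=C(C3=O)[C@@H]1Oc2ccc([C@@H](C)O)cc2[C@@H]1O3 | intermediate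
19 | lactone 17 with a (1R)-1-(triethylsilyloxy)ethyl group at C5 (2S,3S) | C=C(C3=O)[C@@H]1Oc2ccc([C@@H](C)O[Si](CC)(CC)CC)cc2[C@@H]1O3 | intermediate
20 | lactol of 19 (lactone carbonyl reduced to CH–OH, formed as its aluminium alkoxide, not isolated) | C=C(C3O)[C@@H]1Oc2ccc([C@@H](C)O[Si](CC)(CC)CC)cc2[C@@H]1O3 | intermediate
21 | (2S,3S)-2-(3-hydroxyprop-1-en-2-yl)-5-[(1R)-1-(triethylsilyloxy)ethyl]-2,3-dihydrobenzofuran-3-ol | C=C(CO)[C@@H]1Oc2ccc([C@@H](C)O[Si](CC)(CC)CC)cc2[C@@H]1O | intermediate
22 | (2S,3S)-2-[3-(tert-butyldiphenylsilyloxy)prop-1-en-2-yl]-5-[(1R)-1-(triethylsilyloxy)ethyl]-2,3-dihydrobenzofuran-3-ol | C=C(CO[Si](c3ccccc3)(c3ccccc3)C(C)(C)C)[C@@H]1Oc2ccc([C@@H](C)O[Si](CC)(CC)CC)cc2[C@@H]1O | intermediate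
23 | (2S,3S)-3-acetoxy-2-[3-(tert-butyldiphenylsilyloxy)prop-1-en-2-yl]-5-[(1R)-1-(triethylsilyloxy)ethyl]-2,3-dihydrobenzofuran | C=C(CO[Si](c3ccccc3)(c3ccccc3)C(C)(C)C)[C@@H]1Oc2ccc([C@@H](C)O[Si](CC)(CC)CC)cc2[C@@H]1OC(C)=O | intermediate
24 | (2S,3S)-3-acetoxy-2-[3-(tert-butyldiphenylsilyloxy)prop-1-en-2-yl]-5-[(1R)-1-hydroxyethyl]-2,3-dihydrobenzofuran | C=C(CO[Si](c3ccccc3)(c3ccccc3)C(C)(C)C)[C@@H]1Oc2ccc([C@@H](C)O)cc2[C@@H]1OC(C)=O | intermediate
25 | angelic acid, (Z)-2-methylbut-2-enoic acid | C/C=C(/C)C(=O)O | starting material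
26 | angelic 2,4,6-trichlorobenzoic anhydride (not isolated) | C/C=C(/C)C(=O)OC(=O)c1c(Cl)cc(Cl)cc1Cl | intermediate
27 | (2S,3S)-3-acetoxy-2-[3-(tert-butyldiphenylsilyloxy)prop-1-en-2-yl]-5-[(1R)-1-(angeloyloxy)ethyl]-2,3-dihydrobenzofuran | C=C(CO[Si](c3ccccc3)(c3ccccc3)C(C)(C)C)[C@@H]1Oc2ccc([C@@H](C)OC(=O)/C(C)=C\C)cc2[C@@H]1OC(C)=O | intermediate
28 | (2S,3S)-3-acetoxy-2-(3-hydroxyprop-1-en-2-yl)-5-[(1R)-1-(angeloyloxy)ethyl]-2,3-dihydrobenzofuran | C=C(CO)[C@@H]1Oc2ccc([C@@H](C)OC(=O)/C(C)=C\C)cc2[C@@H]1OC(C)=O | intermediate
29 | (2S,3S)-3-acetoxy-2-(3-oxoprop-1-en-2-yl)-5-[(1R)-1-(angeloyloxy)ethyl]-2,3-dihydrobenzofuran | C=C(C=O)[C@@H]1Oc2ccc([C@@H](C)OC(=O)/C(C)=C\C)cc2[C@@H]1OC(C)=O | target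

Total step count: 19. Longest linear sequence: 19 steps (1 to 29); angelic acid 25 enters in step 17 as purchased.

Steps most likely to fail

Step 10 (proposed new method). The C3 iodide or the C3 radical may lose the C2 hydrogen and aromatise to a benzofuran instead of closing the lactone. The carboxyl radical may also decarboxylate, or ring A may be iodinated. The fallback replaces the carboxyl radical by an alkoxy radical, using the known hypoiodite reaction of alcohols (remote C–H etherification through 1,5-hydrogen transfer). It sets out from ester 13. Reduction with the (S)-oxazaborolidine and BH3·SMe2 should give methyl 2-[(2R)-5-[(1R)-1-hydroxyethyl]-2,3-dihydrobenzofuran-2-yl]prop-2-enoate F1. Et3SiCl and imidazole then give methyl 2-[(2R)-5-[(1R)-1-(triethylsilyloxy)ethyl]-2,3-dihydrobenzofuran-2-yl]prop-2-enoate F2. iBu2AlH at −78 °C reduces the ester to 2-[(2R)-5-[(1R)-1-(triethylsilyloxy)ethyl]-2,3-dihydrobenzofuran-2-yl]prop-2-en-1-ol F3. PhI(OAc)2, I2 and visible light convert the alcohol into its hypoiodite; the alkoxy radical takes the C3 hydrogen through the same six-membered geometry and the ring closes to the cis-fused 3-methylenetetrahydrofuran ether (2S,3S) F4. Allylic oxidation of the ring CH2 next to oxygen with CrO3·3,5-dimethylpyrazole in CH2Cl2 at −20 °C, a known way from 3-methylenetetrahydrofurans to α-methylene lactones, returns the route at lactone 19.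

Step 8. The ring closure may give low enantioselectivity. Enantiopurity may also erode, because the amine can add again to the product acrylate and expel the rather acidic phenoxide. The fallback gives up asymmetric catalysis for resolution. It sets out from carbonate 12, which is closed with DABCO (10 mol %) in toluene to methyl 2-(5-acetyl-2,3-dihydrobenzofuran-2-yl)prop-2-enoate (racemic) F5. The enantiomers are separated by preparative chromatography on a polysaccharide-carbamate chiral stationary phase, and the (R) enantiomer is 13, where the route is rejoined.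

Step 5. Enolisation and self-aldol condensation of the arylacetaldehyde may outrun the slow amine-catalysed addition, and the silyl group may move to the new alkoxide. The fallback uses a preformed vinyl metal instead of amine catalysis. Hydroalumination of methyl propiolate with iBu2AlH and N-methylmorpholine N-oxide in THF at 0 °C should give [1-(methoxycarbonyl)vinyl]diisobutylaluminium F6. It is added to aldehyde 8 at −78 °C, where the aldehyde should react ahead of the aryl ketone, and aqueous work-up returns the route at alcohol 10.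

Further compounds
F1 | step 10 | methyl 2-[(2R)-5-[(1R)-1-hydroxyethyl]-2,3-dihydrobenzofuran-2-yl]prop-2-enoate | C=C(C(=O)OC)[C@@H]1Oc2ccc([C@@H](C)O)cc2C1
F2 | step 10 | methyl 2-[(2R)-5-[(1R)-1-(triethylsilyloxy)ethyl]-2,3-dihydrobenzofuran-2-yl]prop-2-enoate | C=C(C(=O)OC)[C@@H]1Oc2ccc([C@@H](C)O[Si](CC)(CC)CC)cc2C1
F3 | step 10 | 2-[(2R)-5-[(1R)-1-(triethylsilyloxy)ethyl]-2,3-dihydrobenzofuran-2-yl]prop-2-en-1-ol | C=C(CO)[C@@H]1Oc2ccc([C@@H](C)O[Si](CC)(CC)CC)cc2C1
F4 | step 10 | cis-fused 3-methylenetetrahydrofuran ether (2S,3S), the analogue of 19 with CH2 in place of the lactone carbonyl | C=C(C3)[C@@H]1Oc2ccc([C@@H](C)O[Si](CC)(CC)CC)cc2[C@@H]1O3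
F5 | step 8 | methyl 2-(5-acetyl-2,3-dihydrobenzofuran-2-yl)prop-2-enoate (racemic) | C=C(C(=O)OC)C1Oc2ccc(C(C)=O)cc2C1
F6 | step 5 | [1-(methoxycarbonyl)vinyl]diisobutylaluminium | C=C(C(=O)OC)[Al](CC(C)C)CC(C)C
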